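**Retrosynthetic overview**

1. The strategy rests on ring C: a benzene-1,3-diol whose C1 carries the (E)-ethene bridge to ring B, so that both hydroxyls (C3, C5) are meta to the carbon substituent. This 1,3,5 alternation is what an aldol-folded poly-β-carbonyl chain gives and what electrophilic substitution of a resorcinol cannot give.
2. The target is traced back through deprotection, decarboxylation and saponification to an acetonide-masked resorcylate stilbene, in which the extra carboxyl carbon of the chain is still present.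
3. Key disconnection: the ring C bond between the olefin-bearing carbon and the carboxyl-bearing carbon is opened to a cinnamoyl diketo-dioxinone. This is made by Claisen acylation of a keto-dioxinone dianion with the imidazolide of a benzodioxane cinnamic acid.
4. The cinnamic acid comes from a (2R,3R)-benzodioxane aldehyde, assembled from a Sharpless epoxy alcohol (from syringaldehyde) and 4-O-allyl protocatechualdehyde. The C7–O bond forms by epoxide opening and the C8–O bond by Mitsunobu closure; the two inversions give the trans-(7R,8R) ring.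
5. Ring order: rings A and B are purchased arenes, the 1,4-dioxane ring closes in step 9, and ring C is built last, in step 13.

Key step: step 13

Assumption: the 3,5-dimethoxy-4-(methoxymethoxy)phenyl ring is taken as close to electronically neutral (two meta methoxy groups, a twisted para acetal oxygen), so its benzylic epoxide behaves as an ordinary trans-3-arylglycidol; the keto-dioxinone and diketo-dioxinone are drawn as keto tautomers.

Abbreviations: ArA = 3,5-dimethoxy-4-(methoxymethoxy)phenyl; BD = (2R,3R)-2-{[tert-butyl(dimethyl)silyl]oxymethyl}-3-ArA-2,3-dihydro-1,4-benzodioxin-6-yl; C7 = aryl-bearing dioxane carbon, C8 = its neighbour, C9 = the CH2O carbon.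

**Route**

Step 1
Reactants: 1 syringaldehyde
Product: 2 3,5-dimethoxy-4-(methoxymethoxy)benzaldehyde
Conditions: MOMCl, iPr2NEt, CH2Cl2, 0 °C → rt
Reagents that add atoms: chloromethyl methyl ether, COCCl
Why: O-alkylation of the phenoxide (methoxymethyl protection) gives an acetal that should survive every basic, reductive and organometallic step ahead and fall to acid at the end.

Step 2
Reactants: 2 3,5-dimethoxy-4-(methoxymethoxy)benzaldehyde; 3 triethyl phosphonoacetate
Product: 4 ethyl (E)-3-(ArA)prop-2-enoate
Conditions: NaH, THF, 0 °C → rt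
Reagents that add atoms: none
Why: Horner–Wadsworth–Emmons olefination with a stabilised phosphonate anion should give the (E)-cinnamate.

Step 3
Reactants: 4 ethyl (E)-3-(ArA)prop-2-enoate
Product: 5 (E)-3-(ArA)prop-2-en-1-ol
Conditions: iBu2AlH, CH2Cl2, −78 °C; aq. potassium sodium tartrate work-up
Reagents that add atoms: none
Why: 1,2-reduction of the conjugated ester by the aluminium hydride at low temperature should give the allylic alcohol without touching the alkene or the acetal.

Step 4
Reactants: 5 (E)-3-(ArA)prop-2-en-1-ol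
Product: 6 [(2S,3S)-3-(ArA)oxiran-2-yl]methanol
Conditions: Ti(OiPr)4 (10 mol %), L-(+)-DET (12 mol %), TBHP, 4 Å MS, CH2Cl2, −20 °C; non-acidic work-up
Reagents that add atoms: tert-butyl hydroperoxide, CC(C)(C)OO
Why: Katsuki–Sharpless asymmetric epoxidation: with L-(+)-diethyl tartrate the titanium tartrate complex delivers oxygen to the face of an (E)-3-substituted allylic alcohol that gives the (2S,3S)-epoxide, setting both future ring stereocentres.

Step 5
Reactants: 7 3,4-dihydroxybenzaldehyde
Product: 8 4-(allyloxy)-3-hydroxybenzaldehyde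
Conditions: allyl bromide, NaHCO3, NaI (cat.), DMF, 40 °C
Reagents that add atoms: allyl bromide, C=CCBr
Why: The 4-hydroxyl, para to the formyl group, is the more acidic one, so the weak base ionises it alone and regioselective Williamson alkylation leaves the 3-hydroxyl free.

Step 6
Reactants: 6 [(2S,3S)-3-(ArA)oxiran-2-yl]methanol; 8 4-(allyloxy)-3-hydroxybenzaldehyde
Product: 9 4-(allyloxy)-3-[(1R,2S)-1-(ArA)-2,3-dihydroxypropoxy]benzaldehyde
Conditions: K2CO3, EtOH–H2O, 80 °C
Reagents that add atoms: none
Why: SN2 opening of the trans-3-arylglycidol by the aryloxide should occur at benzylic C3 with inversion (3S becomes the 1R aryloxy carbon, C2 keeps its S hydroxyl), and carbonate forms the phenoxide but not the alkoxide that a Payne rearrangement would need.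

Step 7
Reactants: 9 4-(allyloxy)-3-[(1R,2S)-1-(ArA)-2,3-dihydroxypropoxy]benzaldehyde
Product: 10 4-(allyloxy)-3-[(1R,2S)-3-[tert-butyl(dimethyl)silyl]oxy-1-(ArA)-2-hydroxypropoxy]benzaldehyde
Conditions: TBSCl, imidazole, CH2Cl2, 0 °C
Reagents that add atoms: tert-butyldimethylsilyl chloride, CC(C)(C)[Si](C)(C)Cl
Why: Silylation is selective for the primary hydroxyl over the hindered secondary one and leaves the C8 hydroxyl free for ring closure.

Step 8
Reactants: 10 4-(allyloxy)-3-[(1R,2S)-3-[tert-butyl(dimethyl)silyl]oxy-1-(ArA)-2-hydroxypropoxy]benzaldehyde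
Product: 11 3-[(1R,2S)-3-[tert-butyl(dimethyl)silyl]oxy-1-(ArA)-2-hydroxypropoxy]-4-hydroxybenzaldehyde
Conditions: Pd(PPh3)4 (cat.), morpholine, THF, rt
Reagents that add atoms: none
Why: Tsuji–Trost deallylation: zerovalent palladium ionises the aryl allyl ether (a para-formyl phenoxide is a good leaving group) and morpholine traps the π-allyl fragment, under neutral conditions that spare the aldehyde, silyl ether and acetal.

Step 9
Reactants: 11 3-[(1R,2S)-3-[tert-butyl(dimethyl)silyl]oxy-1-(ArA)-2-hydroxypropoxy]-4-hydroxybenzaldehyde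
Product: 12 (2R,3R)-2-{[tert-butyl(dimethyl)silyl]oxymethyl}-3-(ArA)-2,3-dihydro-1,4-benzodioxine-6-carbaldehyde
Conditions: PPh3, DIAD, THF, 0 °C → rt
Reagents that add atoms: none
Why: Intramolecular Mitsunobu etherification: the acidic 4-hydroxyl displaces the activated C8 oxygen in a 6-exo-tet closure with inversion (S to R), which together with the inversion of step 6 gives the trans-(2R,3R) benzodioxane.

Step 10
Reactants: 12 (2R,3R)-2-{[tert-butyl(dimethyl)silyl]oxymethyl}-3-(ArA)-2,3-dihydro-1,4-benzodioxine-6-carbaldehyde; 13 malonic acid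
Product: 15 (E)-3-(BD)prop-2-enoic acid, via arylidenemalonic acid 14 (not isolated)
Conditions: pyridine, piperidine (cat.), 90 °C; citric acid work-up
Reagents that add atoms: none
Why: Knoevenagel–Doebner condensation followed by decarboxylation in hot pyridine should give the (E)-cinnamic acid, and the weakly basic medium does not affect the silyl ether, the acetal or the benzylic ethers.

Step 11
Reactants: 16 2,2,6-trimethyl-4H-1,3-dioxin-4-one
Product: 17 2,2-dimethyl-6-(2-oxopropyl)-4H-1,3-dioxin-4-one
Conditions: LiN(SiMe3)2 (2 equiv), THF, −78 °C; AcCl (1 equiv), −78 → −20 °C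
Reagents that add atoms: acetyl chloride, CC(=O)Cl
Why: The lithium dienolate formed at the 6-methyl group is C-acylated by acetyl chloride (vinylogous Claisen acylation), the second equivalent of base taking up the proton of the more acidic keto-dioxinone product.

Step 12
Reactants: 15 (E)-3-(BD)prop-2-enoic acid; 17 2,2-dimethyl-6-(2-oxopropyl)-4H-1,3-dioxin-4-one
Product: 19 6-[(E)-6-(BD)-2,4-dioxohex-5-en-1-yl]-2,2-dimethyl-4H-1,3-dioxin-4-one, via acyl imidazolide 18 (not isolated)
Conditions: 15, CDI, THF, rt; solution added to 17 (3 equiv) + LiN(iPr)2 (6 equiv), THF, −78 → −40 °C; then 1 M HCl to pH 3, 0 °C; product used promptly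
Reagents that add atoms: 1,1'-carbonyldiimidazole, O=C(n1ccnc1)n1ccnc1 (its imidazole is carried only in 18)
Why: CDI turns the acid into acyl imidazolide 18, which acylates the methyl-derived terminal carbon of the dianion of 17 in a crossed Claisen condensation, the hard lithium enolate adding to the acyl carbon and not the β-carbon, while surplus dianion absorbs the imidazole N–H and the acidic diketone product.

Step 13
Reactants: 19 6-[(E)-6-(BD)-2,4-dioxohex-5-en-1-yl]-2,2-dimethyl-4H-1,3-dioxin-4-one
Product: 21 7-hydroxy-2,2-dimethyl-5-[(E)-2-(BD)ethenyl]-4H-1,3-benzodioxin-4-one, via cyclic aldol adduct 20 (not isolated)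
Conditions: Et3N, CH2Cl2, rt
Reagents that add atoms: none
Why: Et3N reversibly enolises the chain; enolisation of the methylene next to the dioxinone gives a dienolate whose dioxinone C5 adds to the styryl ketone carbonyl to give aldol 20, which loses water while the remaining ring ketone enolises, so ring C should emerge aromatic with one hydroxyl free and the other held in the acetonide ester (an intramolecular aldol condensation–aromatisation, the known base-mediated conversion of diketo-dioxinones into resorcylates and the laboratory counterpart of stilbene-synthase folding). Ring C closes in a 6-(enolendo)-exo-trig mode, the nucleophilic C5=C6 unit lying inside the new ring and the carbonyl oxygen outside it, which Baldwin's enolate rules allow. No stereocentre remains from the step: the carbinol carbon of 20 becomes an arene carbon, the (E)-olefin is untouched, and C7 and C8 are inert to a tertiary amine at room temperature. The selectivity needed is carbon–carbon aldol closure over conjugate addition of a diketone enol oxygen to the enone β-carbon (dihydropyranone) and over Claisen attack on the carboxyl carbon (acylphloroglucinol folding). The dioxinone secures it: it holds the carboxyl as a poorly electrophilic vinylogous carbonate and makes C5 a soft carbon nucleophile six atoms from the styryl ketone, while the oxa-Michael adduct can revert under the same base and the aromatic product cannot.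

Step 14
Reactants: 21 7-hydroxy-2,2-dimethyl-5-[(E)-2-(BD)ethenyl]-4H-1,3-benzodioxin-4-one
Product: 22 2,4-dihydroxy-6-[(E)-2-(BD)ethenyl]benzoic acid
Conditions: KOH, H2O–1,4-dioxane (degassed), 70 °C; then 1 M HCl, 0 °C, to pH 3–4
Reagents that add atoms: potassium hydroxide, [K+].[OH-]
Why: Saponification of the aryl acetonide ester releases acetone and the resorcylic acid; the acetal and aryl ethers are base-stable, the primary silyl ether is expected to survive (any loss converges at step 16), and cold, brief acidification avoids lactonisation onto the stilbene.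

Step 15
Reactants: 22 2,4-dihydroxy-6-[(E)-2-(BD)ethenyl]benzoic acid
Product: 23 5-[(E)-2-(BD)ethenyl]benzene-1,3-diol
Conditions: DMSO, 110 °C, argon
Reagents that add atoms: none
Why: Thermal protodecarboxylation of a 2,4-dihydroxy-6-substituted benzoic acid is easy because the ortho and para hydroxyls favour ipso-protonation and the flanking styryl group twists the carboxyl out of plane; this removes the carbon that the biosynthesis also discards.

Step 16
Reactants: 23 5-[(E)-2-(BD)ethenyl]benzene-1,3-diol
Product: 25 target, via C9 alcohol MOM ether 24 (not isolated)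
Conditions: HCl (ca. 1 M), MeOH, rt → 40 °C, dark, argon
Reagents that add atoms: none
Why: Acid-catalysed methanolysis should cleave the primary silyl ether first and then the aryl methoxymethyl acetal, with solvent methanol trapping the methoxymethyl cation as dimethoxymethane so that it cannot alkylate the resorcinol ring, under conditions mild enough to keep the trans benzylic ether intact.

**Compound list**

1 | syringaldehyde (4-hydroxy-3,5-dimethoxybenzaldehyde) | COc1cc(C=O)cc(OC)c1O | starting material
2 | 3,5-dimethoxy-4-(methoxymethoxy)benzaldehyde | COCOc1c(OC)cc(C=O)cc1OC | intermediate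
3 | triethyl phosphonoacetate | CCOC(=O)CP(=O)(OCC)OCC | starting material
4 | ethyl (E)-3-[3,5-dimethoxy-4-(methoxymethoxy)phenyl]prop-2-enoate | CCOC(=O)/C=C/c1cc(OC)c(OCOC)c(OC)c1 | intermediate
5 | (E)-3-[3,5-dimethoxy-4-(methoxymethoxy)phenyl]prop-2-en-1-ol | OC/C=C/c1cc(OC)c(OCOC)c(OC)c1 | intermediate
6 | [(2S,3S)-3-[3,5-dimethoxy-4-(methoxymethoxy)phenyl]oxiran-2-yl]methanol | OC[C@@H]1O[C@H]1c1cc(OC)c(OCOC)c(OC)c1 | intermediate
7 | 3,4-dihydroxybenzaldehyde | O=Cc1ccc(O)c(O)c1 | starting material
8 | 4-(allyloxy)-3-hydroxybenzaldehyde | C=CCOc1ccc(C=O)cc1O | intermediate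
9 | 4-(allyloxy)-3-{(1R,2S)-1-[3,5-dimethoxy-4-(methoxymethoxy)phenyl]-2,3-dihydroxypropoxy}benzaldehyde | O=Cc1ccc(OCC=C)c(O[C@@H]([C@@H](O)CO)c2cc(OC)c(OCOC)c(OC)c2)c1 | intermediate
10 | 4-(allyloxy)-3-{(1R,2S)-3-[tert-butyl(dimethyl)silyl]oxy-1-[3,5-dimethoxy-4-(methoxymethoxy)phenyl]-2-hydroxypropoxy}benzaldehyde | O=Cc1ccc(OCC=C)c(O[C@@H]([C@@H](O)CO[Si](C)(C)C(C)(C)C)c2cc(OC)c(OCOC)c(OC)c2)c1 | intermediate
11 | 3-{(1R,2S)-3-[tert-butyl(dimethyl)silyl]oxy-1-[3,5-dimethoxy-4-(methoxymethoxy)phenyl]-2-hydroxypropoxy}-4-hydroxybenzaldehyde | O=Cc1ccc(O)c(O[C@@H]([C@@H](O)CO[Si](C)(C)C(C)(C)C)c2cc(OC)c(OCOC)c(OC)c2)c1 | intermediate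
12 | (2R,3R)-2-{[tert-butyl(dimethyl)silyl]oxymethyl}-3-[3,5-dimethoxy-4-(methoxymethoxy)phenyl]-2,3-dihydro-1,4-benzodioxine-6-carbaldehyde | COCOc1c(OC)cc([C@H]2Oc3cc(C=O)ccc3O[C@@H]2CO[Si](C)(C)C(C)(C)C)cc1OC | intermediate
13 | malonic acid | OC(=O)CC(=O)O | starting material
14 | 2-[(BD)methylidene]propanedioic acid (BD as defined above) | COCOc1c(OC)cc([C@H]2Oc3cc(C=C(C(=O)O)C(=O)O)ccc3O[C@@H]2CO[Si](C)(C)C(C)(C)C)cc1OC | intermediate (not isolated)
15 | (E)-3-(BD)prop-2-enoic acid | COCOc1c(OC)cc([C@H]2Oc3cc(/C=C/C(=O)O)ccc3O[C@@H]2CO[Si](C)(C)C(C)(C)C)cc1OC | intermediate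
16 | 2,2,6-trimethyl-4H-1,3-dioxin-4-one | CC1=CC(=O)OC(C)(C)O1 | starting material
17 | 2,2-dimethyl-6-(2-oxopropyl)-4H-1,3-dioxin-4-one | CC(=O)CC1=CC(=O)OC(C)(C)O1 | intermediate
18 | (E)-1-(imidazol-1-yl)-3-(BD)prop-2-en-1-one | COCOc1c(OC)cc([C@H]2Oc3cc(/C=C/C(=O)n4ccnc4)ccc3O[C@@H]2CO[Si](C)(C)C(C)(C)C)cc1OC | intermediate (not isolated)
19 | 6-[(E)-6-(BD)-2,4-dioxohex-5-en-1-yl]-2,2-dimethyl-4H-1,3-dioxin-4-one | COCOc1c(OC)cc([C@H]2Oc3cc(/C=C/C(=O)CC(=O)CC4=CC(=O)OC(C)(C)O4)ccc3O[C@@H]2CO[Si](C)(C)C(C)(C)C)cc1OC | intermediate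
20 | 5-hydroxy-2,2-dimethyl-5-[(E)-2-(BD)ethenyl]-5,6-dihydro-4H-1,3-benzodioxine-4,7(8H)-dione (either epimer at the carbinol carbon) | COCOc1c(OC)cc([C@H]2Oc3cc(/C=C/C4(O)CC(=O)CC5=C4C(=O)OC(C)(C)O5)ccc3O[C@@H]2CO[Si](C)(C)C(C)(C)C)cc1OC | intermediate (not isolated)
21 | 7-hydroxy-2,2-dimethyl-5-[(E)-2-(BD)ethenyl]-4H-1,3-benzodioxin-4-one | COCOc1c(OC)cc([C@H]2Oc3cc(/C=C/c4cc(O)cc5OC(C)(C)OC(=O)c45)ccc3O[C@@H]2CO[Si](C)(C)C(C)(C)C)cc1OC | intermediate
22 | 2,4-dihydroxy-6-[(E)-2-(BD)ethenyl]benzoic acid | COCOc1c(OC)cc([C@H]2Oc3cc(/C=C/c4cc(O)cc(O)c4C(=O)O)ccc3O[C@@H]2CO[Si](C)(C)C(C)(C)C)cc1OC | intermediate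
23 | 5-[(E)-2-(BD)ethenyl]benzene-1,3-diol | COCOc1c(OC)cc([C@H]2Oc3cc(/C=C/c4cc(O)cc(O)c4)ccc3O[C@@H]2CO[Si](C)(C)C(C)(C)C)cc1OC | intermediate
24 | 5-[(E)-2-{(2R,3R)-3-[3,5-dimethoxy-4-(methoxymethoxy)phenyl]-2-(hydroxymethyl)-2,3-dihydro-1,4-benzodioxin-6-yl}ethenyl]benzene-1,3-diol | COCOc1c(OC)cc([C@H]2Oc3cc(/C=C/c4cc(O)cc(O)c4)ccc3O[C@@H]2CO)cc1OC | intermediate (not isolated)
25 | 5-[(E)-2-[(2R,3R)-3-(4-hydroxy-3,5-dimethoxyphenyl)-2-(hydroxymethyl)-2,3-dihydro-1,4-benzodioxin-6-yl]ethenyl]benzene-1,3-diol | COc1cc([C@H]2Oc3cc(/C=C/c4cc(O)cc(O)c4)ccc3O[C@@H]2CO)cc(OC)c1O | target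

**Step count**

Total: 16 steps. Longest linear sequence: 14 steps (steps 1–4, 6–10, 12–16).

**Steps most likely to fail**

Step 13 (key step). The risk is that an enol oxygen of the diketone adds to the styryl enone and closes a dihydropyranone, or that the chain dehydrates to a pyranone, faster than C5 attacks the styryl ketone, so the chain never aromatises. The fallback drops chain folding for ring C and attaches a preformed resorcinol. It sets out from aldehyde 12: Wittig methylenation (Ph3PCH3Br, KOtBu, THF, 0 °C) should give the styrene (2R,3R)-2-{[tert-butyl(dimethyl)silyl]oxymethyl}-6-ethenyl-3-(ArA)-2,3-dihydro-1,4-benzodioxine F1. A Mizoroki–Heck arylation of F1 with purchased 5-iodobenzene-1,3-diol (Pd(OAc)2, P(o-tol)3, Et3N, DMF, 90 °C) should then give the (E)-stilbene. This is compound 23, where the route is rejoined before the final deprotection.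

Step 12. The risk is that the dianion adds to the β-carbon of the cinnamoyl imidazolide or is O-acylated, and that proton transfer from imidazole and from the diketone product quenches it, so the Claisen condensation stalls or over-acylates. The fallback changes the acyl donor and how it is made. It sets out from aldehyde 12: Horner–Wadsworth–Emmons olefination with purchased diethyl [2-(methoxy(methyl)amino)-2-oxoethyl]phosphonate (NaH, THF, 0 °C) should give the (E)-N-methoxy-N-methyl-3-(BD)prop-2-enamide F2. Addition of F2 to the dianion of 17 (LiN(iPr)2, THF, −78 °C) gives a chelated tetrahedral adduct that cannot over-react and releases the diketone only on acidic work-up. The route is rejoined at 19.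

Step 6. The risk is that the aryloxide attacks C2, or attacks C1 after Payne isomerisation of the free epoxy alcohol, or that the protic medium solvolyses the epoxide and partial ionisation at the benzylic carbon erodes the inversion. The fallback removes the free hydroxyl before the opening and uses an anhydrous medium. It sets out from 6: silylation (TBSCl, imidazole, CH2Cl2, 0 °C) should give tert-butyl{[(2S,3S)-3-(ArA)oxiran-2-yl]methoxy}dimethylsilane F3. No Payne isomer can form from F3, and its C2 is deactivated by the adjacent silyloxymethyl group. Opening with phenol 8 (Cs2CO3, DMF, 80 °C) should then give the benzylic aryl ether with inversion. The route is rejoined at 10.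

**Further compounds**

F1 | step 13 | (2R,3R)-2-{[tert-butyl(dimethyl)silyl]oxymethyl}-6-ethenyl-3-[3,5-dimethoxy-4-(methoxymethoxy)phenyl]-2,3-dihydro-1,4-benzodioxine | COCOc1c(OC)cc([C@H]2Oc3cc(C=C)ccc3O[C@@H]2CO[Si](C)(C)C(C)(C)C)cc1OC
F2 | step 12 | (E)-N-methoxy-N-methyl-3-(BD)prop-2-enamide | COCOc1c(OC)cc([C@H]2Oc3cc(/C=C/C(=O)N(C)OC)ccc3O[C@@H]2CO[Si](C)(C)C(C)(C)C)cc1OC
F3 | step 6 | tert-butyl{[(2S,3S)-3-[3,5-dimethoxy-4-(methoxymethoxy)phenyl]oxiran-2-yl]methoxy}dimethylsilane | CC(C)(C)[Si](C)(C)OC[C@@H]1O[C@H]1c1cc(OC)c(OCOC)c(OC)c1
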